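**Assumption:** germacrone (natural isolate sold in multigram lots) is taken as a cheap commercial starting material; locants follow germacrane/guaiane numbering (isopropyl on C7, acyloxy on C8).

## Retrosynthetic overview

1. Target ⇐ α-face epoxidation of a guai-3-ene; the oxirane is the last ring formed.
2. Guai-3-ene ⇐ dehydration of the C4 tertiary alcohol of a guaiane-4,10-diol 8-veratrate.
3. Guaiane 5/7 core ⇐ transannular epoxide–olefin cyclization of a (4S,5S)-4,5-epoxygermacr-1(10)-ene (C1–C5 bond), with the C10 cation caught by the C8 veratrate carbonyl.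
4. Epoxygermacrene ⇐ catalyst-controlled epoxidation ⇐ veratrate ⇐ cis-alcohol (dynamic kinetic resolution) ⇐ dihydrogermacrone ⇐ germacrone.
5. Ring order: ten-membered carbocycle (bought with germacrone) → cyclopentane and cycloheptane together in one transannular step → oxirane.

## Route

Step 1
Reactants: 1 germacrone, (1(10)E,4E)-germacra-1(10),4,7(11)-trien-8-one
Product: 2 (±)-(1(10)E,4E)-germacra-1(10),4-dien-8-one (7,11-dihydrogermacrone, racemic at C7)
Conditions: Li, liquid NH3, THF, t-BuOH (1 equiv), −78 °C; then NH4Cl
Reagents that add atoms: none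
Why: Dissolving-metal (Birch-type) conjugate reduction of the tetrasubstituted enone runs through the radical anion and the lithium enolate, leaves the two isolated trisubstituted ring olefins untouched, and protonation of the enolate at C7 on quench gives the ketone as a racemate whose C7 centre is deliberately left labile for step 2.

Step 2
Reactants: 2 (±)-(1(10)E,4E)-germacra-1(10),4-dien-8-one
Product: 3 (7R,8R,1(10)E,4E)-germacra-1(10),4-dien-8-ol (isopropyl and hydroxyl cis)
Conditions: H2 (8 atm), RuCl2[(S)-BINAP][(R,R)-DPEN] (0.5 mol%), t-BuOK (2 mol%), i-PrOH, 25 °C (BINAP = 2,2'-bis(diphenylphosphino)-1,1'-binaphthyl, DPEN = 1,2-diphenylethylenediamine)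
Reagents that add atoms: none
Why: Noyori asymmetric hydrogenation with dynamic kinetic resolution, in which the base racemises C7 through the enolate while the carbonyl-selective catalyst reduces one enantiomer on one face, sets C7 and C8 together as the cis-(7R,8R) alcohol in the same sense as cis-(1R,2R)-2-isopropylcyclohexanol is formed from racemic 2-isopropylcyclohexanone, and this catalyst class does not reduce C=C bonds.

Step 3
Reactants: 3 (7R,8R,1(10)E,4E)-germacra-1(10),4-dien-8-ol; 4 3,4-dimethoxybenzoyl chloride (veratroyl chloride)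
Product: 5 (7R,8R,1(10)E,4E)-germacra-1(10),4-dien-8-yl 3,4-dimethoxybenzoate
Conditions: pyridine, 4-(dimethylamino)pyridine (catalytic), CH2Cl2, 0 °C to rt
Reagents that add atoms: 3,4-dimethoxybenzoyl chloride (compound 4), COc1ccc(C(Cl)=O)cc1OC
Why: DMAP-catalysed acylation (acyl transfer through the N-acylpyridinium ion) of the only hydroxyl group touches no stereocentre and places the electron-rich aroyl group of the target at C8 early so that it can serve as the internal nucleophile in step 5.

Step 4
Reactants: 5 (7R,8R,1(10)E,4E)-germacra-1(10),4-dien-8-yl 3,4-dimethoxybenzoate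
Product: 6 (4S,5S,7R,8R,1(10)E)-4,5-epoxygermacr-1(10)-en-8-yl 3,4-dimethoxybenzoate
Conditions: 1,2:4,5-di-O-isopropylidene-β-L-erythro-2,3-hexodiulo-2,6-pyranose (L-Shi ketone, 0.3 equiv), 30% H2O2 (1.3 equiv), MeCN–EtOH–CH2Cl2, aq K2CO3/EDTA, 0 °C
Reagents that add atoms: hydrogen peroxide, OO
Why: In this Shi asymmetric epoxidation (chiral dioxirane, spiro transition state) the C4=C5 olefin reacts first because C1=C10 is homoallylic to the C8 acyloxy group and shielded by it, and since a ring E-olefin can only be attacked on its outer face the L-configured ketone (S,S-selective for this olefin type) picks the interconverting ring conformer with C15 pointing down and gives the (4S,5S)-epoxide under reagent control.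

Step 5
Reactants: 6 (4S,5S,7R,8R,1(10)E)-4,5-epoxygermacr-1(10)-en-8-yl 3,4-dimethoxybenzoate
Product: 8 (1R,4S,5S,7R,8R,10S)-4,10-dihydroxyguaian-8-yl 3,4-dimethoxybenzoate (1αH, 5βH, 4β-OH, 10β-OH), via dioxanylium zwitterion 7 (not isolated)
Conditions: Sc(OTf)3 (5 mol%), CH2Cl2, −40 to 0 °C; then THF–H2O, rt
Reagents that add atoms: water, O
Why: Proposed new method: Lewis-acid opening of the (4S,5S)-epoxide makes C5 electrophilic and the C1=C10 olefin attacks it across the ring (5-exo, inversion at C5 giving H-5β with the oxygen left as the 4β-alkoxide, and because the epoxide with its methyl locked downward can only react through the ring conformer with C14 up, the down/down arrangement being the one germacradiene conformer that is not populated, C1 is formed with H-1α and the fusion is trans), the tertiary C10 cation is then captured on its β face by the carbonyl oxygen of the 8β-veratrate as a six-membered 2-aryl-1,3-dioxan-2-ylium ion that fixes 10β-O, and aqueous work-up hydrolyses this ion and equilibrates the acyl group onto the secondary C8 oxygen; the closest known reaction types are the acid-mediated transannular cyclisation of 4,5-epoxygermacranes to guaianes (parthenolide to micheliolide) and the capture of carbocations by neighbouring esters as acyloxonium ions (Woodward–Prévost type).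

Step 6
Reactants: 8 (1R,4S,5S,7R,8R,10S)-4,10-dihydroxyguaian-8-yl 3,4-dimethoxybenzoate
Product: 9 (1R,5S,7R,8R,10S)-10-hydroxyguai-3-en-8-yl 3,4-dimethoxybenzoate
Conditions: Ph2S[OC(CF3)2Ph]2 (Martin sulfurane, 2.2 equiv), CH2Cl2, 0 °C to rt; then aq NaHCO3
Reagents that add atoms: none
Why: In this Martin sulfurane dehydration the C4 alkoxysulfonium ion loses H-3 to give the endocyclic trisubstituted cyclopentene, as in the known dehydration of 4-hydroxyguaianes to guai-3-enes, whereas any ionisation at C10 only regenerates the cation of step 5, which is re-captured by the 8β-veratrate and returned as the 10β-alcohol at work-up, so no stereocentre changes.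

Step 7
Reactants: 9 (1R,5S,7R,8R,10S)-10-hydroxyguai-3-en-8-yl 3,4-dimethoxybenzoate
Product: 10 (1R,3R,4S,5S,7R,8R,10S)-3,4-epoxy-10-hydroxyguaian-8-yl 3,4-dimethoxybenzoate (CNP0304846.1)
Conditions: 1,2:4,5-di-O-isopropylidene-β-D-erythro-2,3-hexodiulo-2,6-pyranose (D-Shi ketone, 0.3 equiv), 30% H2O2 (1.5 equiv), MeCN–EtOH–CH2Cl2, aq K2CO3/EDTA, 0 °C
Reagents that add atoms: hydrogen peroxide, OO
Why: Shi epoxidation with the D-fructose-derived ketone adds oxygen to the trisubstituted cyclopentene on the face that gives the (3R,4S)-oxirane (the α face, the same facial sense as in (R,R)-1-phenylcyclohexene oxide), so C3 and C4 are set by the reagent, and the buffered medium leaves the ester, the tertiary alcohol and the acid-sensitive product intact.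

## Compound list

1 | germacrone, (1(10)E,4E)-germacra-1(10),4,7(11)-trien-8-one | C/C1=C\CC/C(C)=C/CC(=C(C)C)C(=O)C1 | starting material
2 | (±)-(1(10)E,4E)-germacra-1(10),4-dien-8-one (racemic at C7) | C/C1=C\CC/C(C)=C/CC(C(C)C)C(=O)C1 | intermediate
3 | (7R,8R,1(10)E,4E)-germacra-1(10),4-dien-8-ol | C/C1=C\CC/C(C)=C/C[C@H](C(C)C)[C@H](O)C1 | intermediate
4 | 3,4-dimethoxybenzoyl chloride (veratroyl chloride) | COc1ccc(C(Cl)=O)cc1OC | starting material
5 | (7R,8R,1(10)E,4E)-germacra-1(10),4-dien-8-yl 3,4-dimethoxybenzoate | C/C1=C\CC/C(C)=C/C[C@H](C(C)C)[C@H](OC(=O)c2ccc(OC)c(OC)c2)C1 | intermediate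
6 | (4S,5S,7R,8R,1(10)E)-4,5-epoxygermacr-1(10)-en-8-yl 3,4-dimethoxybenzoate | C/C1=C\CC[C@]2(C)O[C@H]2C[C@H](C(C)C)[C@H](OC(=O)c3ccc(OC)c(OC)c3)C1 | intermediate
7 | dioxanylium zwitterion: 1αH,5βH-guaiane with O8 and O10 bridged as a 2-(3,4-dimethoxyphenyl)-1,3-dioxan-2-ylium ion and the 4β-alkoxide | COc1ccc(C(=[O+]5)O[C@@H]2C[C@@]5(C)[C@@H]3CC[C@](C)([O-])[C@H]3C[C@@H]2C(C)C)cc1OC | intermediate
8 | (1R,4S,5S,7R,8R,10S)-4,10-dihydroxyguaian-8-yl 3,4-dimethoxybenzoate | COc1ccc(C(=O)O[C@@H]2C[C@](C)(O)[C@@H]3CC[C@](C)(O)[C@H]3C[C@@H]2C(C)C)cc1OC | intermediate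
9 | (1R,5S,7R,8R,10S)-10-hydroxyguai-3-en-8-yl 3,4-dimethoxybenzoate | COc1ccc(C(=O)O[C@@H]2C[C@](C)(O)[C@@H]3CC=C(C)[C@H]3C[C@@H]2C(C)C)cc1OC | intermediate
10 | (1R,3R,4S,5S,7R,8R,10S)-3,4-epoxy-10-hydroxyguaian-8-yl 3,4-dimethoxybenzoate (CNP0304846.1) | COc1ccc(C(=O)O[C@@H]2C[C@](C)(O)[C@@H]3C[C@H]4O[C@@]4(C)[C@H]3C[C@@H]2C(C)C)cc1OC | target

## Step count and risks

Total step count: 7. Longest linear sequence: 7 steps (1 to 10).

Steps most likely to fail:

**Step 5 (transannular cyclization).** The ring fusion rests on a conformational argument. The C10 cation may also be taken by the C4 oxygen (4,10-oxide) or lose a proton instead of being caught by the ester.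

**Step 6 (selective dehydration).** Two tertiary alcohols are present, and the C10 cation could eliminate instead of being re-captured. The fallback sets out from epoxide 6. The cyclization of step 5 is quenched at −78 °C with i-Bu2AlH instead of water, so that dioxanylium 7 (or the ortho ester derived from it) is reduced to the cyclic 3,4-dimethoxybenzylidene acetal of the 8,10-diol with free 4β-hydroxyl F3. Its only free hydroxyl is dehydrated with Martin sulfurane to the guai-3-ene acetal F4. The acetal is then opened oxidatively with 2,3-dichloro-5,6-dicyano-1,4-benzoquinone in wet CH2Cl2, which regenerates the dioxanylium ion, hydrolyses it and delivers the hydroxy veratrate. The route is rejoined at compound 9.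

**Step 2 (dynamic kinetic resolution).** The base needed for racemisation may move the C1=C10 bond into conjugation, and selectivity on a ten-membered ketone is untested. The fallback sets out from ketone 2 and separates the relative and absolute stereocontrol. Reduction with LiBH(s-Bu)3 in THF at −78 °C gives the racemic cis-(7R*,8R*)-germacra-1(10),4-dien-8-ol F1. Lipase-catalysed acetylation (Candida antarctica lipase B, vinyl acetate) takes the (8R) enantiomer, as the empirical rule for secondary alcohols predicts, to (7R,8R)-germacra-1(10),4-dien-8-yl acetate F2, which is separated from the unreacted enantiomer. Methanolysis (K2CO3 catalytic, MeOH) returns the route at compound 3.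

## Further compounds

F1 | step 2 | racemic cis-(7R*,8R*)-germacra-1(10)E,4E-dien-8-ol | C/C1=C\CC/C(C)=C/C[C@H](C(C)C)[C@H](O)C1.C/C1=C\CC/C(C)=C/C[C@@H](C(C)C)[C@@H](O)C1
F2 | step 2 | (7R,8R)-germacra-1(10)E,4E-dien-8-yl acetate | C/C1=C\CC/C(C)=C/C[C@H](C(C)C)[C@H](OC(C)=O)C1
F3 | step 6 | 8,10-O-(3,4-dimethoxybenzylidene) acetal of 1αH,5βH-guaiane-4β,8β,10β-triol (aryl equatorial) | COc1ccc([C@@H](O5)O[C@@H]2C[C@@]5(C)[C@@H]3CC[C@](C)(O)[C@H]3C[C@@H]2C(C)C)cc1OC
F4 | step 6 | 8,10-O-(3,4-dimethoxybenzylidene) acetal of 1αH,5βH-guai-3-ene-8β,10β-diol (aryl equatorial) | COc1ccc([C@@H](O5)O[C@@H]2C[C@@]5(C)[C@@H]3CC=C(C)[C@H]3C[C@@H]2C(C)C)cc1OC
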